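**Retrosynthetic overview**
1. The target comes from its dimethyl ether (7-OMe on the chlorinated half, 4'-OMe on the other half) by a final global O-demethylation.
2. The hindered C8–O diaryl ether bond is cut to an isoflavone ortho-quinone diazide (fragment 1) and a 4'-phenol (fragment 2). It is made by carbene O–H insertion (new step), which also returns the free 7-OH.
3. Fragment 1 comes from formononetin by C8 azo coupling, reductive cleavage to the 8-amine, and diazotisation.
4. Fragment 2 comes from 8-chlorodaidzein by 7-O-selective methylation. The chlorine is bought in place with 2-chlororesorcinol.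
5. Ring order: the pyranone ring of each half is closed first and separately (deoxybenzoin plus one carbon). All benzene rings are bought, and no ring is formed after the union.

**Assumption:** the target SMILES holds no stereocentre and no hindered axis, so the compound is achiral and "single enantiomer" calls for no stereocontrol.

**Step 1**
Reactants: 1 resorcinol; 2 4-methoxyphenylacetic acid
Product: 4 formononetin (7-hydroxy-3-(4-methoxyphenyl)-4H-chromen-4-one), via deoxybenzoin 3 (not isolated)
Conditions: BF3·OEt2 (solvent), 85 °C, 1.5 h; then DMF, MsCl (3 equiv), 50 → 90 °C, 2 h; ice water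
Reagents that add atoms: N,N-dimethylformamide, CN(C)C=O
Why: Friedel–Crafts C-acylation of resorcinol at C4 gives the ortho-hydroxy deoxybenzoin, and the Vilsmeier-type iminium salt from DMF/MsCl then inserts one carbon at the activated methylene and closes the pyranone onto the ortho phenol (deoxybenzoin isoflavone synthesis); no stereocentre is formed.

**Step 2**
Reactants: 4 formononetin
Product: 5 7-hydroxy-3-(4-methoxyphenyl)-8-[(E)-(4-nitrophenyl)diazenyl]-4H-chromen-4-one
Conditions: 4-O2NC6H4N2BF4 (1.05 equiv), Na2CO3 (2 equiv), THF/H2O 1:1, 0 °C, 2 h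
Reagents that add atoms: 4-nitrobenzenediazonium tetrafluoroborate, [O-][N+](=O)c1ccc(cc1)[N+]#N.F[B-](F)(F)F
Why: Azo coupling (electrophilic aromatic substitution) works because only ring A carries a phenolate under cold carbonate, and the C7–C8 bond of 7-hydroxychromones has the higher double-bond character, so the strongly electrophilic diazonium ion attacks C8 as in 2-naphthol couplings and gives the hydrogen-bonded E azo dye.

**Step 3**
Reactants: 5 the 8-arylazo isoflavone
Product: 6 8-amino-7-hydroxy-3-(4-methoxyphenyl)-4H-chromen-4-one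
Conditions: Na2S2O4 (8 equiv), THF/EtOH/H2O, 60 °C, 1 h, N2
Reagents that add atoms: none
Why: Dithionite reductive cleavage of an ortho-hydroxyazo dye is the classical route to ortho-aminophenols; it also reduces the nitro group of the spent arene and leaves the pyranone enone and the methyl ether untouched.

**Step 4**
Reactants: 6 the 8-amino-7-hydroxyisoflavone
Product: 7 8-diazonio-3-(4-methoxyphenyl)-4-oxo-4H-chromen-7-olate (ortho-quinone diazide)
Conditions: t-BuONO (1.2 equiv), Cl3CCO2H (5 mol %), THF, 0 °C, 1 h, dark
Reagents that add atoms: tert-butyl nitrite, CC(C)(C)ON=O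
Why: Aprotic diazotisation with an alkyl nitrite and catalytic acid, as used to make benzenediazonium-2-carboxylate, gives a diazonium ion whose acidic ortho 7-OH loses its proton at once, so the neutral quinone diazide separates directly.

**Step 5**
Reactants: 8 2-chlororesorcinol; 9 4-hydroxyphenylacetic acid
Product: 11 8-chlorodaidzein (8-chloro-7-hydroxy-3-(4-hydroxyphenyl)-4H-chromen-4-one), via chlorodeoxybenzoin 10 (not isolated)
Conditions: BF3·OEt2 (solvent), 90 °C, 3 h; then DMF, MsCl (3 equiv), 50 → 90 °C, 2 h; ice water
Reagents that add atoms: N,N-dimethylformamide, CN(C)C=O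
Why: This is the same Friedel–Crafts acylation and one-carbon cyclisation as step 1; C4 and C6 of 2-chlororesorcinol are equivalent, so a single ketone forms, ring closure through the hydroxyl next to chlorine fixes Cl at C8, and free phenols are tolerated in the BF3 medium.

**Step 6**
Reactants: 11 8-chlorodaidzein
Product: 12 8-chloro-3-(4-hydroxyphenyl)-7-methoxy-4H-chromen-4-one
Conditions: MeI (1.1 equiv), KHCO3 (1.2 equiv), DMF, 35 °C, 12 h
Reagents that add atoms: iodomethane, CI
Why: This is a Williamson ether synthesis under acidity control: the 7-OH (vinylogous acid, ortho chlorine) is more than three pKa units more acidic than the 4'-OH, so hydrogen carbonate ionises and methylates only O7.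

**Step 7**
Reactants: 7 the ortho-quinone diazide; 12 the 4'-phenol (1.5 equiv)
Product: 13 8-chloro-3-(4-{[7-hydroxy-3-(4-methoxyphenyl)-4-oxo-4H-chromen-8-yl]oxy}phenyl)-7-methoxy-4H-chromen-4-one
Conditions: Rh2(esp)2 (2 mol %; esp = α,α,α',α'-tetramethyl-1,3-benzenedipropionate), 4 Å MS, ClCH2CH2Cl, 60 °C, 7 added over 4 h by syringe pump, dark
Reagents that add atoms: none
Why: Proposed new method: carbene O–H insertion used as a diaryl ether synthesis between two isoflavone halves, in which the divalent rhodium dimer Rh2(esp)2 expels N2 from the chromone-fused quinone diazide to give an electrophilic quinoid carbene at C8, the only free hydroxyl offered (4'-OH of 12) adds through oxygen to an oxonium ylide, and a 1,4-proton shift to the neighbouring C7 carbonyl oxygen re-aromatises ring A, so the hindered C8–O bond and the free 7-OH arise together without base; slow addition in the dark holds back Wolff ring contraction and carbene dimerisation, sieves exclude water, and the product 7-OH (acidic, flanked by the new aryloxy group) is too poor a nucleophile to compete; the closest known reaction type is the dirhodium carboxylate catalysed O–H insertion of diazonaphthoquinones and α-diazocarbonyl compounds into alcohols, which has not been shown for benzopyranone-fused quinone diazides or for a phenol partner of this kind; no stereocentre is formed.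

**Step 8**
Reactants: 13 the dimethyl ether
Product: 14 bisoflavolin J (8-chloro-7-hydroxy-3-(4-{[7-hydroxy-3-(4-hydroxyphenyl)-4-oxo-4H-chromen-8-yl]oxy}phenyl)-4H-chromen-4-one)
Conditions: BBr3 (10 equiv), CH2Cl2, −78 °C → rt, 16 h; then H2O
Reagents that add atoms: none
Why: In Lewis acid ether cleavage, bromide attacks only the sp3 methyl carbons of the boron-complexed aryl methyl ethers, so the diaryl ether, the aryl chloride and both pyranones survive, as is usual in the last step of ether-linked biflavonoid syntheses.

**Compound list**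
1 | resorcinol | Oc1cccc(O)c1 | starting material
2 | 4-methoxyphenylacetic acid | COc1ccc(CC(=O)O)cc1 | starting material
3 | 1-(2,4-dihydroxyphenyl)-2-(4-methoxyphenyl)ethan-1-one | COc1ccc(CC(=O)c2ccc(O)cc2O)cc1 | intermediate
4 | formononetin, 7-hydroxy-3-(4-methoxyphenyl)-4H-chromen-4-one | COc1ccc(cc1)-c1coc2cc(O)ccc2c1=O | intermediate
5 | 7-hydroxy-3-(4-methoxyphenyl)-8-[(E)-(4-nitrophenyl)diazenyl]-4H-chromen-4-one | COc1ccc(cc1)-c1coc2c(/N=N/c3ccc(cc3)[N+](=O)[O-])c(O)ccc2c1=O | intermediate
6 | 8-amino-7-hydroxy-3-(4-methoxyphenyl)-4H-chromen-4-one | COc1ccc(cc1)-c1coc2c(N)c(O)ccc2c1=O | intermediate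
7 | 8-diazonio-3-(4-methoxyphenyl)-4-oxo-4H-chromen-7-olate | COc1ccc(cc1)-c1coc2c([N+]#N)c([O-])ccc2c1=O | intermediate
8 | 2-chlororesorcinol | Oc1cccc(O)c1Cl | starting material
9 | 4-hydroxyphenylacetic acid | OC(=O)Cc1ccc(O)cc1 | starting material
10 | 1-(3-chloro-2,4-dihydroxyphenyl)-2-(4-hydroxyphenyl)ethan-1-one | O=C(Cc1ccc(O)cc1)c1ccc(O)c(Cl)c1O | intermediate
11 | 8-chlorodaidzein, 8-chloro-7-hydroxy-3-(4-hydroxyphenyl)-4H-chromen-4-one | O=c1c(-c2ccc(O)cc2)coc2c(Cl)c(O)ccc12 | intermediate
12 | 8-chloro-3-(4-hydroxyphenyl)-7-methoxy-4H-chromen-4-one | O=c1c(-c2ccc(O)cc2)coc2c(Cl)c(OC)ccc12 | intermediate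
13 | 8-chloro-3-(4-{[7-hydroxy-3-(4-methoxyphenyl)-4-oxo-4H-chromen-8-yl]oxy}phenyl)-7-methoxy-4H-chromen-4-one | O=c1c(-c2ccc(Oc3c(O)ccc4c(=O)c(-c5ccc(OC)cc5)coc34)cc2)coc2c(Cl)c(OC)ccc12 | intermediate
14 | bisoflavolin J (achiral) | O=c1c(-c2ccc(Oc3c(O)ccc4c(=O)c(-c5ccc(O)cc5)coc34)cc2)coc2c(Cl)c(O)ccc12 | target

**Total step count:** 8.
**Longest linear sequence:** 6 steps (1, 2, 3, 4, 7, 8). Steps 5 and 6 form the second branch.

**Three steps most likely to fail**

**Step 7 (proposed new step).**
- Risks: Wolff ring contraction of 7, C-arylation ortho to the phenol of 12 instead of O-attack, and insertion into traces of water or into the product.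
- Fallback with known chemistry only. It sets out from 7 and comes back to the route at 14.
- Compound 7 is treated with KI in aqueous H2SO4/MeCN at 0 °C to rt (Sandmeyer-type iodo-dediazoniation). This gives 7-hydroxy-8-iodo-3-(4-methoxyphenyl)-4H-chromen-4-one F1.
- MeI and K2CO3 in acetone then give 8-iodo-7-methoxy-3-(4-methoxyphenyl)-4H-chromen-4-one F2.
- An Ullmann-type ether coupling of this iodide with phenol 12 follows. Conditions are the monovalent copper salt CuI (10 mol %), picolinic acid (20 mol %), K3PO4, DMSO, 90 °C, a system made for doubly ortho-substituted partners. It gives 8-chloro-7-methoxy-3-(4-{[7-methoxy-3-(4-methoxyphenyl)-4-oxo-4H-chromen-8-yl]oxy}phenyl)-4H-chromen-4-one F3.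
- BBr3 in CH2Cl2, as in step 8, cleaves all three methyl ethers to 14.

**Step 2 (azo coupling).**
- Risks: a C6/C8 mixture, slow coupling on the carbonyl-deactivated phenolate, decay of the diazonium salt, or opening of the pyranone in base.
- The fallback brings in nitrogen by base-free radical nitration instead. It sets out from 4 and comes back at 6.
- Compound 4 is stirred with t-BuONO (3 equiv) in THF at rt. This reagent nitrates only free phenols (O-nitrosation, homolysis, recombination with NO2), so the anisole ring is spared. It gives 7-hydroxy-3-(4-methoxyphenyl)-8-nitro-4H-chromen-4-one F4.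
- F4 is purified by chromatography and recognised by the H5/H6 pair of doublets (J about 9 Hz).
- Reduction with Na2S2O4 under the conditions of step 3 then gives 6.

**Step 6 (selective 7-O-methylation).**
- Risks: 4'-O-methylation or double methylation that is hard to separate.
- The fallback replaces direct selection by an acetate relay. It sets out from 11 and comes back at 12.
- Ac2O in pyridine gives 4-(7-acetoxy-8-chloro-4-oxo-4H-chromen-3-yl)phenyl acetate F5.
- PhSH (1 equiv) with imidazole in NMP at 0 °C removes only the more activated 7-O-acetyl group, which is the usual behaviour of flavonoid peracetates. This gives 4-(8-chloro-7-hydroxy-4-oxo-4H-chromen-3-yl)phenyl acetate F6.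
- MeI and K2CO3 in acetone at rt give 4-(8-chloro-7-methoxy-4-oxo-4H-chromen-3-yl)phenyl acetate F7.
- Catalytic K2CO3 in MeOH at rt transesterifies the remaining acetate to give 12.

**Further compounds**
F1 | step 7 | 7-hydroxy-8-iodo-3-(4-methoxyphenyl)-4H-chromen-4-one | COc1ccc(cc1)-c1coc2c(I)c(O)ccc2c1=O
F2 | step 7 | 8-iodo-7-methoxy-3-(4-methoxyphenyl)-4H-chromen-4-one | COc1ccc(cc1)-c1coc2c(I)c(OC)ccc2c1=O
F3 | step 7 | 8-chloro-7-methoxy-3-(4-{[7-methoxy-3-(4-methoxyphenyl)-4-oxo-4H-chromen-8-yl]oxy}phenyl)-4H-chromen-4-one | O=c1c(-c2ccc(Oc3c(OC)ccc4c(=O)c(-c5ccc(OC)cc5)coc34)cc2)coc2c(Cl)c(OC)ccc12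
F4 | step 2 | 7-hydroxy-3-(4-methoxyphenyl)-8-nitro-4H-chromen-4-one | COc1ccc(cc1)-c1coc2c([N+](=O)[O-])c(O)ccc2c1=O
F5 | step 6 | 4-(7-acetoxy-8-chloro-4-oxo-4H-chromen-3-yl)phenyl acetate | CC(=O)Oc1ccc(cc1)-c1coc2c(Cl)c(OC(C)=O)ccc2c1=O
F6 | step 6 | 4-(8-chloro-7-hydroxy-4-oxo-4H-chromen-3-yl)phenyl acetate | CC(=O)Oc1ccc(cc1)-c1coc2c(Cl)c(O)ccc2c1=O
F7 | step 6 | 4-(8-chloro-7-methoxy-4-oxo-4H-chromen-3-yl)phenyl acetate | CC(=O)Oc1ccc(cc1)-c1coc2c(Cl)c(OC)ccc2c1=O
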